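**Retrosynthetic overview**

1. The (E)-acrylic acid is made last from an aryl aldehyde (Knoevenagel–Doebner). The side chain, numbered C1′ (benzylic CH2) to C8′, is built on that aldehyde.
2. Key disconnection: the C3′–C4′ bond between the methyl-bearing alkene carbon and the acetoxy-bearing stereocentre, made by a nickel-catalysed enantioconvergent decarboxylative alkenylation of the racemic redox-active ester 15 with the (Z)-alkenyl iodide 9.
3. Enabling feature: C4′ is an O-acetyl carbinol carbon directly bonded to the sp2 carbon C3′. As the α-carbon of an α-acetoxy acid it gives, on decarboxylation, a planar oxygen-stabilised radical (so a racemate suffices) whose acetate C=O can chelate nickel. C3′ enters as an alkenyl iodide whose Z geometry is set in step 1 and retained through the coupling.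
4. 9 comes from but-2-yn-1-ol (hydroalumination/iodination, bromination) and the Grignard reagent of acetal-protected 3-bromo-4-methoxybenzaldehyde. 15 comes from methyl glycidate and 2-methylprop-1-enylmagnesium bromide (opening, saponification, acetylation, N-hydroxyphthalimide ester).
5. No ring is formed in the route: the benzene ring is bought with 5, and the only temporary ring is the dioxolane of 6–8, opened again in step 4.

Key step: step 8

Remark on the chemistry: the sense of induction of the chiral bis(oxazoline) ligand in step 8 cannot be predicted with certainty for this radical. It is assumed that one antipode of the ligand (both are commercially available) gives the (R)-acetate, and that antipode is the one meant in step 8. Compounds 10 and 12–15 are racemic by design.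

**Route**

Step 1
Reactants: 1 but-2-yn-1-ol
Product: 3 (Z)-3-iodobut-2-en-1-ol, via alkenylalanate 2 (not isolated)
Conditions: NaAlH2(OCH2CH2OMe)2 (Red-Al), THF, 0 °C → rt; then I2, THF, −78 → 0 °C
Reagents that add atoms: iodine, II
Why: Hydroxyl-directed trans-hydroalumination of the propargylic alcohol puts aluminium on the distal alkyne carbon inside a five-membered oxaluminacycle, and iodinolysis of the C–Al bond with retention should give only the Z-iodoalkene (iodine cis to CH2OH), which sets the geometry of the later C2′=C3′ alkene.

Step 2
Reactants: 3 (Z)-3-iodobut-2-en-1-ol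
Product: 4 (Z)-1-bromo-3-iodobut-2-ene
Conditions: CBr4, PPh3, CH2Cl2, 0 °C
Reagents that add atoms: carbon tetrabromide, BrC(Br)(Br)Br
Why: The Appel reaction converts the primary allylic alcohol into the bromide under neutral conditions by SN2 displacement of the oxyphosphonium group, without touching the alkenyl iodide or its geometry.

Step 3
Reactants: 5 3-bromo-4-methoxybenzaldehyde
Product: 6 2-(3-bromo-4-methoxyphenyl)-1,3-dioxolane
Conditions: ethylene glycol, p-TsOH (cat.), toluene, reflux (Dean–Stark)
Reagents that add atoms: ethylene glycol, OCCO
Why: Acid-catalysed acetalisation with azeotropic removal of water masks the aldehyde for the Grignard step.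

Step 4
Reactants: 6 2-(3-bromo-4-methoxyphenyl)-1,3-dioxolane; 4 (Z)-1-bromo-3-iodobut-2-ene
Product: 9 3-[(2Z)-3-iodobut-2-en-1-yl]-4-methoxybenzaldehyde, via aryl Grignard reagent 7 (not isolated), via iodoalkenyl dioxolane 8 (not isolated)
Conditions: Mg, LiCl, THF, rt; then Li2CuCl4 (3 mol %), 4, −20 → 0 °C; then 1 M HCl, THF, rt
Reagents that add atoms: water, O
Why: Magnesium insertion into the aryl bromide followed by a copper-catalysed Grignard cross-coupling with the primary allylic bromide (SN2 allylic substitution) should join the arene to C1′ with the alkenyl iodide and its Z geometry intact, and the acidic work-up hydrolyses the dioxolane to the aldehyde.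

Step 5
Reactants: 10 methyl oxirane-2-carboxylate (racemic methyl glycidate); 11 2-methylprop-1-enylmagnesium bromide
Product: 13 2-hydroxy-5-methylhex-4-enoic acid (racemic), via hydroxy ester 12 (not isolated)
Conditions: CuBr·SMe2 (10 mol %), THF, −40 °C; then LiOH, MeOH/H2O, rt; then 1 M HCl
Reagents that add atoms: lithium hydroxide, [Li+].[OH-]
Why: Copper-catalysed epoxide opening by the alkenyl Grignard reagent at the unsubstituted C3 of the glycidate should give the α-hydroxy ester, which is saponified in the same flask; the stereocentre is left racemic because step 8 erases it.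

Step 6
Reactants: 13 2-hydroxy-5-methylhex-4-enoic acid (racemic)
Product: 14 2-acetoxy-5-methylhex-4-enoic acid (racemic)
Conditions: Ac2O, pyridine, DMAP (cat.), CH2Cl2, 0 °C → rt; then H2O
Reagents that add atoms: acetic anhydride, CC(=O)OC(C)=O
Why: DMAP-catalysed O-acetylation of the secondary alcohol is standard acyl transfer, and the aqueous work-up returns the free carboxylic acid.

Step 7
Reactants: 14 2-acetoxy-5-methylhex-4-enoic acid (racemic)
Product: 15 1,3-dioxoisoindolin-2-yl 2-acetoxy-5-methylhex-4-enoate (racemic redox-active ester)
Conditions: N-hydroxyphthalimide, DIC, DMAP (cat.), CH2Cl2, 0 °C → rt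
Reagents that add atoms: N-hydroxyphthalimide, ON1C(=O)c2ccccc2C1=O
Why: Carbodiimide (Steglich-type) esterification with N-hydroxyphthalimide gives the redox-active ester that will release the α-acetoxyalkyl radical.

Step 8
Reactants: 15 1,3-dioxoisoindolin-2-yl 2-acetoxy-5-methylhex-4-enoate (racemic); 9 3-[(2Z)-3-iodobut-2-en-1-yl]-4-methoxybenzaldehyde
Product: 16 (2Z,4R)-1-(5-formyl-2-methoxyphenyl)-3,7-dimethylocta-2,6-dien-4-yl acetate
Conditions: NiBr2·diglyme (10 mol %), cyclopropane-1,1-diyl-bridged bis(indanyl-oxazoline) ligand (single antipode, 12 mol %), TDAE (1.5 equiv), NaI (0.5 equiv), DMA, −10 °C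
Reagents that add atoms: none
Why: Proposed new method: zerovalent nickel bearing the chiral bis(oxazoline) adds oxidatively to the C–I bond of 9 with retention of the Z geometry, while single-electron reduction of the N-acyloxyphthalimide 15 (by TDAE or by monovalent nickel) releases phthalimide anion and CO2 and leaves a planar α-acetoxyalkyl radical at C4′, so both enantiomers of 15 converge on one intermediate; capture of this radical by the alkenylnickel species and reductive elimination from trivalent nickel form the C3′–C4′ bond, and TDAE returns the nickel to the cycle. The closest known reaction types are the nickel/bis(oxazoline)-catalysed enantioselective reductive coupling of benzylic N-acyloxyphthalimides with alkenyl bromides, the nickel-catalysed enantioconvergent coupling of racemic α-haloalkyl esters through the same kind of α-acyloxyalkyl radical, and the racemic nickel-catalysed decarboxylative alkenylation of redox-active esters with trisubstituted alkenyl iodides; the new element is a non-benzylic α-acyloxy redox-active ester coupled with an alkenyl iodide under chiral nickel. No ring is closed. The single new stereocentre (C4′, R) is controlled by the chiral ligand on nickel, helped by five-membered chelation of the acetate carbonyl oxygen to nickel, which holds the alkyl group in the chiral pocket during the enantio-determining C–C bond formation. The step needs cross-selectivity (the sp2 iodide reacts by two-electron oxidative addition, the ester only by single-electron reduction), retention of alkene geometry (alkenylnickel intermediates are configurationally stable at low temperature) and tolerance of the aryl aldehyde and the prenyl alkene (the nucleophilic α-oxy radical adds to neither at a competitive rate, and its 3-exo cyclisation onto the prenyl alkene is reversible and unproductive). The acetate is delivered in place, so no protecting-group or acylation step follows.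

Step 9
Reactants: 16 (2Z,4R)-1-(5-formyl-2-methoxyphenyl)-3,7-dimethylocta-2,6-dien-4-yl acetate
Product: 18 (2E)-3-{3-[(2Z,4R)-4-acetoxy-3,7-dimethylocta-2,6-dien-1-yl]-4-methoxyphenyl}prop-2-enoic acid (the target), via arylidenemalonic acid 17 (not isolated)
Conditions: malonic acid, pyridine, piperidine (cat.), 85 °C
Reagents that add atoms: malonic acid, OC(=O)CC(=O)O
Why: Knoevenagel–Doebner condensation of the aryl aldehyde with malonic acid and decarboxylation in pyridine should give the E-cinnamic acid directly as the free acid under weakly basic conditions that neither cleave nor ionise the allylic acetate, and it is placed last because an acrylic acid would trap the radical of step 8.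

**Compound list**

1 | but-2-yn-1-ol | CC#CCO | starting material
2 | sodium 2,2-bis(2-methoxyethoxy)-3-methyl-2,5-dihydro-1,2-oxaluminol-2-uide (cyclic alkenylalanate) | CC1=CCO[Al-]1(OCCOC)OCCOC.[Na+] | intermediate (not isolated)
3 | (Z)-3-iodobut-2-en-1-ol | C/C(I)=C/CO | intermediate
4 | (Z)-1-bromo-3-iodobut-2-ene | C/C(I)=C/CBr | intermediate
5 | 3-bromo-4-methoxybenzaldehyde | COc1ccc(C=O)cc1Br | starting material
6 | 2-(3-bromo-4-methoxyphenyl)-1,3-dioxolane | COc1ccc(C2OCCO2)cc1Br | intermediate
7 | [5-(1,3-dioxolan-2-yl)-2-methoxyphenyl]magnesium bromide | COc1ccc(C2OCCO2)cc1[Mg]Br | intermediate (not isolated)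
8 | 2-{3-[(2Z)-3-iodobut-2-en-1-yl]-4-methoxyphenyl}-1,3-dioxolane | COc1ccc(C2OCCO2)cc1C/C=C(/C)I | intermediate (not isolated)
9 | 3-[(2Z)-3-iodobut-2-en-1-yl]-4-methoxybenzaldehyde | COc1ccc(C=O)cc1C/C=C(/C)I | intermediate
10 | methyl oxirane-2-carboxylate (racemic) | COC(=O)C1CO1 | starting material
11 | 2-methylprop-1-enylmagnesium bromide | CC(C)=C[Mg]Br | starting material
12 | methyl 2-hydroxy-5-methylhex-4-enoate (racemic) | COC(=O)C(O)CC=C(C)C | intermediate (not isolated)
13 | 2-hydroxy-5-methylhex-4-enoic acid (racemic) | CC(C)=CCC(O)C(=O)O | intermediate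
14 | 2-acetoxy-5-methylhex-4-enoic acid (racemic) | CC(=O)OC(CC=C(C)C)C(=O)O | intermediate
15 | 1,3-dioxoisoindolin-2-yl 2-acetoxy-5-methylhex-4-enoate (racemic) | CC(=O)OC(CC=C(C)C)C(=O)ON1C(=O)c2ccccc2C1=O | intermediate
16 | (2Z,4R)-1-(5-formyl-2-methoxyphenyl)-3,7-dimethylocta-2,6-dien-4-yl acetate | COc1ccc(C=O)cc1C/C=C(/C)[C@@H](CC=C(C)C)OC(C)=O | intermediate
17 | 2-({3-[(2Z,4R)-4-acetoxy-3,7-dimethylocta-2,6-dien-1-yl]-4-methoxyphenyl}methylidene)propanedioic acid | COc1ccc(C=C(C(=O)O)C(=O)O)cc1C/C=C(/C)[C@@H](CC=C(C)C)OC(C)=O | intermediate (not isolated)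
18 | (2E)-3-{3-[(2Z,4R)-4-acetoxy-3,7-dimethylocta-2,6-dien-1-yl]-4-methoxyphenyl}prop-2-enoic acid | COc1ccc(/C=C/C(=O)O)cc1C/C=C(/C)[C@@H](CC=C(C)C)OC(C)=O | target

**Summary**

Total step count: 9.
Longest linear sequence: 5 steps (steps 1, 2, 4, 8, 9 from but-2-yn-1-ol, or steps 5, 6, 7, 8, 9 from methyl glycidate).

Steps most likely to fail:

Step 8 (Proposed new method). What may go wrong: insufficient facial discrimination when nickel captures the planar α-acetoxyalkyl radical, or dimerisation and reduction of the radical outrunning the cross-coupling. The fallback uses known chemistry. It sets out from 8, obtained by ending step 4 with a neutral aqueous work-up instead of the HCl hydrolysis, and returns at 16. A catalytic asymmetric Nozaki–Hiyama–Kishi reaction of 8 with 4-methylpent-3-enal F1 (freshly made from commercial 4-methylpent-3-en-1-ol with Dess–Martin periodinane and NaHCO3) would use CrCl2 (cat.), a chiral sulfonamide–oxazoline ligand, NiCl2 (cat.), Mn, Cp2ZrCl2 and LiCl in MeCN. It would form the same C3′–C4′ bond by addition of the alkenylchromium species to the aldehyde and should give (2Z,4R)-1-[5-(1,3-dioxolan-2-yl)-2-methoxyphenyl]-3,7-dimethylocta-2,6-dien-4-ol F2. Acetylation (Ac2O, pyridine, DMAP) would give (2Z,4R)-1-[5-(1,3-dioxolan-2-yl)-2-methoxyphenyl]-3,7-dimethylocta-2,6-dien-4-yl acetate F3, and PPTS in wet acetone would unmask the aldehyde to give 16.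

Step 4. What may go wrong: iodine–magnesium exchange at the alkenyl iodide, or allylic transposition (attack at the iodine-bearing γ-carbon) during the copper-catalysed substitution. The fallback builds the iodoalkene after the aryl–carbon bond. It sets out from 6 (through Grignard reagent 7) and returns at 8, which the acidic work-up of step 4 turns into 9. Coupling of 7 with allyl bromide (Li2CuCl4 cat.) would give 2-(3-allyl-4-methoxyphenyl)-1,3-dioxolane F4. Oxidative cleavage (OsO4 cat., NaIO4, 2,6-lutidine, dioxane/water) would give 2-[5-(1,3-dioxolan-2-yl)-2-methoxyphenyl]acetaldehyde F5. A Stork–Zhao olefination with the ylide from (1-iodoethyl)triphenylphosphonium iodide (ethyltriphenylphosphonium iodide, n-BuLi, I2, then NaN(SiMe3)2, THF, −78 °C) should then give the Z-iodoalkene 8.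

Step 9. What may go wrong: aminolysis or migration of the allylic acetate in hot pyridine/piperidine, or incomplete decarboxylation. The fallback sets out from 16 and returns at 18. A Horner–Wadsworth–Emmons reaction with 2-(trimethylsilyl)ethyl 2-(diethoxyphosphoryl)acetate (LiCl, DBU, MeCN, rt) would give 2-(trimethylsilyl)ethyl (2E)-3-{3-[(2Z,4R)-4-acetoxy-3,7-dimethylocta-2,6-dien-1-yl]-4-methoxyphenyl}prop-2-enoate F6. Fluoride-induced fragmentation of the silylethyl ester (TASF, DMF, 0 °C) would free the acid 18 without touching the acetate.

**Further compounds**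

F1 | step 8 | 4-methylpent-3-enal | CC(C)=CCC=O
F2 | step 8 | (2Z,4R)-1-[5-(1,3-dioxolan-2-yl)-2-methoxyphenyl]-3,7-dimethylocta-2,6-dien-4-ol | COc1ccc(C2OCCO2)cc1C/C=C(/C)[C@@H](CC=C(C)C)O
F3 | step 8 | (2Z,4R)-1-[5-(1,3-dioxolan-2-yl)-2-methoxyphenyl]-3,7-dimethylocta-2,6-dien-4-yl acetate | COc1ccc(C2OCCO2)cc1C/C=C(/C)[C@@H](CC=C(C)C)OC(C)=O
F4 | step 4 | 2-(3-allyl-4-methoxyphenyl)-1,3-dioxolane | COc1ccc(C2OCCO2)cc1CC=C
F5 | step 4 | 2-[5-(1,3-dioxolan-2-yl)-2-methoxyphenyl]acetaldehyde | COc1ccc(C2OCCO2)cc1CC=O
F6 | step 9 | 2-(trimethylsilyl)ethyl (2E)-3-{3-[(2Z,4R)-4-acetoxy-3,7-dimethylocta-2,6-dien-1-yl]-4-methoxyphenyl}prop-2-enoate | COc1ccc(/C=C/C(=O)OCC[Si](C)(C)C)cc1C/C=C(/C)[C@@H](CC=C(C)C)OC(C)=O
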